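**Plan**

1. Cuts (pterocarpan numbering): first the O11–C10a aryl ether bond of ring C, then the C9 O–CH3 bond and the silyl ether at O3; next the C6a–C6b bond joining ring D to the chroman; then O5–C6 and C6–C6a of ring B (one carbon added to an acetyl group); finally O–C(CH3)2 and C2–CH of ring E. This leads back to 2,4,6-trihydroxyacetophenone, 3-methylbut-2-enal and [4-(benzyloxy)phenyl]boronic acid.
2. Enabling feature: in ring D, O11 sits on C10a ortho to C6b and the methoxy oxygen sits on C9 para to C6b. That is the pattern left when the C11a hydroxyl adds to the dienone of a para-quinol made from a plain 4-hydroxyphenyl group and water is then lost.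
3. Forward order: ring A is bought; ring E is annulated (the silylated para oxygen forces the pyran onto an ortho oxygen); ring B follows as a 3-iodochromone; ring D is attached by Suzuki coupling; ring C closes last.
4. Stereochemistry: C6a and C11a (6aS,11aS) are both set in one asymmetric transfer hydrogenation with dynamic kinetic resolution of the racemic isoflavanone, giving the (3S,4S)-cis-isoflavan-4-ol; ring C closure leaves both untouched.
5. End game: methylation of the new C9 phenol and fluoride removal of the silyl ether.

Key step: step 7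

Remark on numbering: tetracyclic compounds use pterocarpan numbering (ring A phenol ring, ring B pyran with O5/C6, ring C dihydrofuran with O11, ring D, ring E dimethylpyran on C1–O/C2). Earlier compounds carry systematic names, with isoflavone numbering added in brackets.
Assumption: the (S,S)-configured transfer-hydrogenation catalyst is taken to give the 4S alcohol, as it does with chroman-4-one and 1-tetralone; should the sense be opposite, the (R,R) catalyst is used and nothing else changes.

**Route**

Step 1
Reactants: 1 2,4,6-trihydroxyacetophenone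
Product: 2 1-{2,6-dihydroxy-4-[(triisopropylsilyl)oxy]phenyl}ethan-1-one
Conditions: TIPSCl (1.05 equiv), imidazole, DMF, 0 °C
Reagents that add atoms: triisopropylsilyl chloride, CC(C)[Si](Cl)(C(C)C)C(C)C
Why: The para hydroxyl is the most acidic and least hindered of the three and is not held in the hydrogen bond to the acetyl carbonyl, so one equivalent of the bulky silyl chloride should silylate it selectively (chemoselective phenol silylation), leaving two equivalent ortho hydroxyls.

Step 2
Reactants: 2 1-{2,6-dihydroxy-4-[(triisopropylsilyl)oxy]phenyl}ethan-1-one; 3 3-methylbut-2-enal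
Product: 5 1-{7-hydroxy-2,2-dimethyl-5-[(triisopropylsilyl)oxy]-2H-chromen-8-yl}ethan-1-one, via ortho-quinone methide 4 (not isolated)
Conditions: 3-methylbut-2-enal (1.1 equiv), ethylenediammonium diacetate (cat.), toluene, reflux
Reagents that add atoms: 3-methylbut-2-enal 3, CC(C)=CC=O
Why: Knoevenagel-type condensation of the enal at the ring carbon between OH and OSi gives ortho-quinone methide 4, which closes by oxa-6π electrocyclization (formal [3+3] chromene annulation); because the para oxygen is silylated only an ortho hydroxyl can become the pyran oxygen and the two ring CH positions are equivalent, so one regioisomer is possible, and about one equivalent of enal keeps the second ortho hydroxyl from annulating.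

Step 3
Reactants: 5 1-{7-hydroxy-2,2-dimethyl-5-[(triisopropylsilyl)oxy]-2H-chromen-8-yl}ethan-1-one
Product: 7 9-iodo-2,2-dimethyl-5-[(triisopropylsilyl)oxy]-2H,10H-pyrano[2,3-f]chromen-10-one, via enaminone 6 (not isolated)
Conditions: Me2NCH(OMe)2, toluene, 85 °C; concentrate; then I2, CHCl3, rt
Reagents that add atoms: N,N-dimethylformamide dimethyl acetal, COC(OC)N(C)C; iodine, II
Why: Condensation of the acetyl methyl group with the formamide acetal gives the enaminone, and iodine then iodinates its α-carbon, the chelated phenol adds to the iminium carbon and dimethylamine is lost (iodine-induced enaminone cyclization to a 3-iodochromone); the enaminone is far more nucleophilic than the chromene alkene or the remaining ring CH.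

Step 4
Reactants: 7 9-iodo-2,2-dimethyl-5-[(triisopropylsilyl)oxy]-2H,10H-pyrano[2,3-f]chromen-10-one; 8 [4-(benzyloxy)phenyl]boronic acid
Product: 9 9-[4-(benzyloxy)phenyl]-2,2-dimethyl-5-[(triisopropylsilyl)oxy]-2H,10H-pyrano[2,3-f]chromen-10-one
Conditions: Pd(dppf)Cl2 (cat.), K3PO4, 1,4-dioxane/H2O (10:1), 60 °C
Reagents that add atoms: [4-(benzyloxy)phenyl]boronic acid 8, OB(O)c1ccc(OCc2ccccc2)cc1
Why: Suzuki–Miyaura coupling of a 3-iodochromone with an arylboronic acid is the standard entry to isoflavones; the benzyl ether keeps ring D free of a phenoxide that could take over the silyl group, and the mild phosphate base at moderate temperature is chosen to spare the silyl ether and the chromone.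

Step 5
Reactants: 9 9-[4-(benzyloxy)phenyl]-2,2-dimethyl-5-[(triisopropylsilyl)oxy]-2H,10H-pyrano[2,3-f]chromen-10-one
Product: 10 rac-9-(4-hydroxyphenyl)-2,2-dimethyl-5-[(triisopropylsilyl)oxy]-3,4,8,9-tetrahydro-2H,10H-pyrano[2,3-f]chromen-10-one
Conditions: H2 (1 atm), Pd/C, EtOAc/EtOH, rt
Reagents that add atoms: none
Why: Heterogeneous hydrogenation should saturate the chromene alkene and the isoflavone C2–C3 alkene and hydrogenolyse the benzyl ether in one operation, while the ketone, a vinylogous ester flanked by the C5 ether oxygen, is reduced much more slowly; C3 forms racemic, which is harmless because the next step equilibrates it.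

Step 6
Reactants: 10 rac-9-(4-hydroxyphenyl)-2,2-dimethyl-5-[(triisopropylsilyl)oxy]-3,4,8,9-tetrahydro-2H,10H-pyrano[2,3-f]chromen-10-one
Product: 11 (9S,10S)-9-(4-hydroxyphenyl)-2,2-dimethyl-5-[(triisopropylsilyl)oxy]-3,4,9,10-tetrahydro-2H,8H-pyrano[2,3-f]chromen-10-ol
Conditions: RuCl[(S,S)-TsDPEN](p-cymene) (cat.), HCO2H, Et3N (excess), EtOAc, 40 °C
Reagents that add atoms: none
Why: Noyori–Ikariya asymmetric transfer hydrogenation with dynamic kinetic resolution: triethylamine epimerizes C3 through the enol, the (S,S) catalyst reduces the (3S)-ketone faster and delivers hydride to the carbonyl face opposite the C3 aryl group, so C4 is set as S by the catalyst and C3 as S with aryl and hydroxyl cis, as is known for isoflavanones.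

Step 7
Reactants: 11 (9S,10S)-9-(4-hydroxyphenyl)-2,2-dimethyl-5-[(triisopropylsilyl)oxy]-3,4,9,10-tetrahydro-2H,8H-pyrano[2,3-f]chromen-10-ol
Product: 15 (6aS,11aS)-9-hydroxy-3-[(triisopropylsilyl)oxy]pterocarpan carrying ring E, via ring D hydroperoxide 12 (not isolated), via para-quinol 13 (not isolated), via oxa-Michael adduct 14 (not isolated)
Conditions: KHSO5 (as Oxone, 2KHSO5·KHSO4·K2SO4), NaHCO3, MeCN/H2O, 0 °C to rt; Me2S; then DBU (cat.), CH2Cl2, rt; then TsOH·H2O (in excess over DBU), rt
Reagents that add atoms: none
Why: Singlet oxygen released from KHSO5 in bicarbonate adds to the phenolate of ring D, the only free phenol because ring A is capped as its silyl ether, to give hydroperoxide 12, which dimethyl sulfide reduces to para-quinol 13, as known for para-alkylphenols. Under the amine base the cis-disposed C11a hydroxyl adds to a β-carbon of the cyclohexadienone (oxa-Michael, 5-exo-trig), forming O11–C10a and ring C in adduct 14. Acid then removes the tertiary C6b hydroxyl together with H10a, and the resulting dienone tautomerizes to the phenol, so O11 ends ortho and the original phenol oxygen para to C6b; the oxygen brought in by the oxidant leaves as water. The closest known reaction type is the oxidative dearomatization, conjugate addition and dehydrative rearomatization sequence of para-quinols that gives meta-functionalized phenols. No lasting stereocentre is made: the centres formed at C6b and C10a are erased on aromatization, both β-carbons lead to the same arene, and C6a and C11a are untouched because the C11a–O bond is never broken. The selectivities needed are chemoselective oxidation of ring D, secured by the silyl ether on ring A, and ring closure before any ionization at the electron-rich benzylic C11a, secured by the cis geometry from step 6 and by running the conjugate addition under base before acid is added.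

Step 8
Reactants: 15 (6aS,11aS)-9-hydroxy-3-[(triisopropylsilyl)oxy]pterocarpan carrying ring E
Product: 16 (6aS,11aS)-9-methoxy-3-[(triisopropylsilyl)oxy]pterocarpan carrying ring E
Conditions: MeI, K2CO3, acetone, 40 °C
Reagents that add atoms: iodomethane, CI
Why: Williamson methylation of the only free phenol; the silyl ether on the electron-rich ring A, no longer conjugated to a carbonyl, should be stable to K2CO3 in acetone.

Step 9
Reactants: 16 (6aS,11aS)-9-methoxy-3-[(triisopropylsilyl)oxy]pterocarpan carrying ring E
Product: 17 CNP0207547.1, (6aS,11aS)-3-hydroxy-9-methoxypterocarpan carrying ring E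
Conditions: Bu4NF, AcOH, THF, 0 °C to rt
Reagents that add atoms: none
Why: Fluoride cleavage of the aryl silyl ether; buffering with acetic acid keeps the electron-rich phenoxide and the benzylic aryl ether away from strongly basic conditions, and the methyl ether and both stereocentres are not affected.

**Compound list**

1 | 2,4,6-trihydroxyacetophenone | CC(=O)c1c(O)cc(O)cc1O | starting material
2 | 1-{2,6-dihydroxy-4-[(triisopropylsilyl)oxy]phenyl}ethan-1-one | CC(=O)c1c(O)cc(O[Si](C(C)C)(C(C)C)C(C)C)cc1O | intermediate
3 | 3-methylbut-2-enal | CC(C)=CC=O | starting material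
4 | ortho-quinone methide, 2-acetyl-3-hydroxy-6-(3-methylbut-2-en-1-ylidene)-5-[(triisopropylsilyl)oxy]cyclohexa-2,4-dien-1-one (not isolated) | CC(=O)C1=C(O)C=C(O[Si](C(C)C)(C(C)C)C(C)C)/C(=C/C=C(C)C)C1=O | intermediate
5 | 1-{7-hydroxy-2,2-dimethyl-5-[(triisopropylsilyl)oxy]-2H-chromen-8-yl}ethan-1-one | CC(=O)c1c(O)cc(O[Si](C(C)C)(C(C)C)C(C)C)c2C=CC(C)(C)Oc12 | intermediate
6 | enaminone, (E)-3-(dimethylamino)-1-{7-hydroxy-2,2-dimethyl-5-[(triisopropylsilyl)oxy]-2H-chromen-8-yl}prop-2-en-1-one (not isolated) | CN(C)/C=C/C(=O)c1c(O)cc(O[Si](C(C)C)(C(C)C)C(C)C)c2C=CC(C)(C)Oc12 | intermediate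
7 | 9-iodo-2,2-dimethyl-5-[(triisopropylsilyl)oxy]-2H,10H-pyrano[2,3-f]chromen-10-one (3-iodochromone; silyloxy at C7, dimethylpyran on C5–O/C6) | O=C1C(I)=COc2cc(O[Si](C(C)C)(C(C)C)C(C)C)c3C=CC(C)(C)Oc3c12 | intermediate
8 | [4-(benzyloxy)phenyl]boronic acid | OB(O)c1ccc(OCc2ccccc2)cc1 | starting material
9 | 9-[4-(benzyloxy)phenyl]-2,2-dimethyl-5-[(triisopropylsilyl)oxy]-2H,10H-pyrano[2,3-f]chromen-10-one (isoflavone; 4'-OBn, 7-OSi) | O=C1C(c2ccc(OCc3ccccc3)cc2)=COc2cc(O[Si](C(C)C)(C(C)C)C(C)C)c3C=CC(C)(C)Oc3c12 | intermediate
10 | rac-9-(4-hydroxyphenyl)-2,2-dimethyl-5-[(triisopropylsilyl)oxy]-3,4,8,9-tetrahydro-2H,10H-pyrano[2,3-f]chromen-10-one (racemic isoflavanone, ring E saturated) | O=C1C(c2ccc(O)cc2)COc2cc(O[Si](C(C)C)(C(C)C)C(C)C)c3CCC(C)(C)Oc3c12 | intermediate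
11 | (9S,10S)-9-(4-hydroxyphenyl)-2,2-dimethyl-5-[(triisopropylsilyl)oxy]-3,4,9,10-tetrahydro-2H,8H-pyrano[2,3-f]chromen-10-ol ((3S,4S)-cis-isoflavan-4-ol) | O[C@@H]1c2c(cc(O[Si](C(C)C)(C(C)C)C(C)C)c3c2OC(C)(C)CC3)OC[C@@H]1c4ccc(O)cc4 | intermediate
12 | ring D hydroperoxide: 11 with the aryl group replaced by 1-hydroperoxy-4-oxocyclohexa-2,5-dien-1-yl (not isolated) | O[C@@H]1c2c(cc(O[Si](C(C)C)(C(C)C)C(C)C)c3c2OC(C)(C)CC3)OC[C@@H]1C4(OO)C=CC(=O)C=C4 | intermediate
13 | para-quinol: 11 with the aryl group replaced by 1-hydroxy-4-oxocyclohexa-2,5-dien-1-yl (not isolated) | O[C@@H]1c2c(cc(O[Si](C(C)C)(C(C)C)C(C)C)c3c2OC(C)(C)CC3)OC[C@@H]1C4(O)C=CC(=O)C=C4 | intermediate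
14 | oxa-Michael adduct: ring C closed, ring D as 6b-hydroxy-7-en-9-one (C6b–OH, C7=C8, C9=O, C10H2, C10a–H); C6b and C10a form without control and are erased in the same step, so they are left undefined (not isolated) | O=C1C=CC2(O)C(C1)O[C@@H]1c3c(cc(O[Si](C(C)C)(C(C)C)C(C)C)c4c3OC(C)(C)CC4)OC[C@H]21 | intermediate
15 | (6aS,11aS)-9-hydroxy-3-[(triisopropylsilyl)oxy]pterocarpan carrying ring E (2,2-dimethyl-3,4-dihydro-2H-pyran on C1–O/C2) | Oc1ccc2c(c1)O[C@@H]1c3c(cc(O[Si](C(C)C)(C(C)C)C(C)C)c4c3OC(C)(C)CC4)OC[C@H]21 | intermediate
16 | (6aS,11aS)-9-methoxy-3-[(triisopropylsilyl)oxy]pterocarpan carrying ring E | COc1ccc2c(c1)O[C@@H]1c3c(cc(O[Si](C(C)C)(C(C)C)C(C)C)c4c3OC(C)(C)CC4)OC[C@H]21 | intermediate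
17 | CNP0207547.1, (6aS,11aS)-3-hydroxy-9-methoxypterocarpan carrying ring E | COc1ccc2c(c1)O[C@@H]1c3c(cc(O)c4c3OC(C)(C)CC4)OC[C@H]21 | target

**Step count and risks**

Total step count: 9. Longest linear sequence: 9 steps, from 1.

Steps most likely to fail:

1. Step 7. Three processes may interfere: the peroxide may also oxidize the electron-rich ring A or the benzylic alcohol; acid may ionize C11a before or after ring closure, leading to elimination toward the isoflav-3-ene and loss of the C6a configuration; and the tertiary alcohol may dehydrate only reluctantly. The fallback closes ring C in the classical way from a 2'-oxygenated ring D. It sets out from iodochromone 7 and comes back at methyl ether 16. Suzuki coupling of 7 with purchased [2-(benzyloxy)-4-methoxyphenyl]boronic acid (Pd(dppf)Cl2, K3PO4) should give the 2'-benzyloxy-4'-methoxyisoflavone F1. Hydrogenation (H2, Pd/C) should give the racemic 2'-hydroxy-4'-methoxyisoflavanone F2. Transfer hydrogenation as in step 6 should give the (3S,4S)-cis-2'-hydroxyisoflavan-4-ol F3. Catalytic TsOH in CH2Cl2 at 0 °C should then close ring C by capture of the C4 benzylic cation by the 2'-phenol, which can only give the cis-fused 16. Step 9 follows unchanged.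

2. Step 6. Reduction of the hindered, electron-rich ketone next to the C5 ether oxygen may be slow, and C3 may epimerize too slowly relative to reduction, which would erode both the cis selectivity and the enantiomeric purity. The fallback replaces catalyst control by substrate control plus resolution. It sets out from 10 and comes back at 11. LiBH(s-Bu)3 in THF at −78 °C should deliver hydride from the face opposite the aryl group and give the racemic cis alcohol, that is 11 together with its (3R,4R)-enantiomer F4. Preparative chromatography on a chiral stationary phase separates them, and F4 can be oxidized with MnO2 back to 10 and recycled.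

3. Step 4. The silyl group on the acidic C7 oxygen (a vinylogous silyl ester) may be hydrolysed or may migrate under the aqueous basic coupling, giving mixtures. The fallback gives up carrying the silyl ether through the coupling. It sets out from 7 and 8 and comes back at 9. The coupling is run with aqueous K2CO3 in dioxane at 90 °C so that the silyl ether is cleaved completely, giving the 7-hydroxyisoflavone F5. Its only free hydroxyl is then silylated again (TIPSCl, imidazole, DMF) to give 9.

**Further compounds**

F1 | step 7 | 9-[2-(benzyloxy)-4-methoxyphenyl]-2,2-dimethyl-5-[(triisopropylsilyl)oxy]-2H,10H-pyrano[2,3-f]chromen-10-one | O=C1C(c2ccc(OC)cc2OCc2ccccc2)=COc2cc(O[Si](C(C)C)(C(C)C)C(C)C)c3C=CC(C)(C)Oc3c12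
F2 | step 7 | rac-9-(2-hydroxy-4-methoxyphenyl)-2,2-dimethyl-5-[(triisopropylsilyl)oxy]-3,4,8,9-tetrahydro-2H,10H-pyrano[2,3-f]chromen-10-one | O=C1C(c2ccc(OC)cc2O)COc2cc(O[Si](C(C)C)(C(C)C)C(C)C)c3CCC(C)(C)Oc3c12
F3 | step 7 | (9S,10S)-9-(2-hydroxy-4-methoxyphenyl)-2,2-dimethyl-5-[(triisopropylsilyl)oxy]-3,4,9,10-tetrahydro-2H,8H-pyrano[2,3-f]chromen-10-ol | O[C@@H]1c2c(cc(O[Si](C(C)C)(C(C)C)C(C)C)c3c2OC(C)(C)CC3)OC[C@@H]1c4ccc(OC)cc4O
F4 | step 6 | (9R,10R)-9-(4-hydroxyphenyl)-2,2-dimethyl-5-[(triisopropylsilyl)oxy]-3,4,9,10-tetrahydro-2H,8H-pyrano[2,3-f]chromen-10-ol (enantiomer of 11) | O[C@H]1c2c(cc(O[Si](C(C)C)(C(C)C)C(C)C)c3c2OC(C)(C)CC3)OC[C@H]1c4ccc(O)cc4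
F5 | step 4 | 9-[4-(benzyloxy)phenyl]-5-hydroxy-2,2-dimethyl-2H,10H-pyrano[2,3-f]chromen-10-one | O=C1C(c2ccc(OCc3ccccc3)cc2)=COc2cc(O)c3C=CC(C)(C)Oc3c12
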